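**Assumption (numbering and configuration).** Eudesmane-type locants are used: ring A = C5–C10; lactone ring B = C7, C8, O, C12, C11 with exocyclic C13; side chain C4 (methyl C15)–C3–C2–C1; ring methyl C14. The SMILES is read as 4S,6R,7R,8R, with H-6, H-7 and H-8 on the same face.

## Structural features

The target is a 1,10-seco-eudesmanolide: a cyclohexene (ring A, C5–C10) cis-fused through C7–C8 to an α-methylene-γ-butyrolactone (ring B, C7–C11(=C13)–C12(=O)–O–C8). Ring A has one double bond, the tetrasubstituted C5=C10; C10 carries methyl C14 and C5 carries the branched chain C4(C15)–C3–C2–C1–OAc. The other half of ring A holds three contiguous stereocentres, C6 (acetoxy), C7 (ring fusion) and C8 (lactone oxygen), all cis, so that O-6 and O-8 flank C7 in a pseudo-symmetric 1,3-syn array. The fourth stereocentre, C4, is exocyclic and is insulated from the triad by the planar C5, so neither element can reliably control the other. Fragile groups are the C11=C13 acrylate (Michael acceptor, prone to migrate into ring B), the allylic C6 acetate and the primary acetate; in addition, any carbonyl at C6 or C8 in a ring that already contains C5=C10 is one β-elimination and one tautomerisation away from a phenol. The real difficulty is to build the all-cis C6/C7/C8 triad next to a fully substituted alkene, with the lactone on O-8 and not O-6, without passing through such a ketone. The key step exploits the fact that C5=C10 is the only bond of ring A with no stereocentre at either end and is the bond that separates the purchased C4 centre from the triad: ring A is closed there, last, by ring-closing metathesis of an open-chain diene in which ring B already holds the two alkenes cis.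

## Logic of the disconnections

**21 ⇒ 20.** The C5=C10 double bond is cut and each carbon is capped with a methylidene. This is the one ring bond whose cleavage touches no stereocentre, and it turns the bicycle into a monocyclic lactone that separates into a C1–C6 piece and a C7–C14 piece. The forward step must form a tetrasubstituted cyclohexene alkene from two 1,1-disubstituted alkenes, one of them hindered, and must leave the C11=C13 acrylate alone.

**20 ⇒ 18 (through 19).** The acyl–oxygen bond C12–O8 is cut, leaving a methyl ester and a silyl ether on O-8. Keeping ring B open until O-6 is acetylated removes the O-6/O-8 ambiguity of lactonisation. The forward step must free O-8 under conditions in which ring closure is faster than acetyl migration from O-6.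

**18 ⇒ 17.** The O6–acetyl bond is cut. The demand is only that acetylation of the hindered C6 carbinol outruns its attack on the ester.

**17 ⇒ 7 + 15 (through 16).** The C6–C7 bond is cut. This is the convergent join; it creates C6 and C7 together and delivers the acrylate C11=C13 in the same event. The forward step must give the syn C6/C7 relationship (closed chair from the Z-allyl unit) and must add to the face of C7 dictated by the existing C8 centre.

**15 ⇒ 14 ⇒ 12 + 13.** The C13–Br bond is cut with allylic transposition, then the C7–C11 bond. This reduces the functionalised allyl bromide to an α-silyloxy aldehyde and 13. The demands are Z-geometry of the trisubstituted alkene and no epimerisation at C8.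

**12 ⇒ 11 ⇒ 10 ⇒ 8 + 9.** After oxidation-level and protecting-group adjustment, the C8–C9 bond is cut (carbonyl-ene retron). Two achiral C4 and C3 units result; the forward step must set C8 by catalysis, and this is the only centre of the triad not relayed.

**7 ⇒ 6 ⇒ 5 ⇒ 4 ⇒ 2 ⇒ 1.** The C5 methylidene is removed (α-methylenation retron), the acetate and the C6 aldehyde are unmasked, and the C1–O bond is traced to the cleaved trisubstituted alkene of 1. C4 is bought; the demand is only that the β-stereocentre is never epimerised.

## Other disconnections considered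

**Alternative 1:** Diels–Alder (the first that comes to mind for a cyclohexene). Cut C6–C7 and C8–C9: the 1-acetoxy diene A1 plus a cis dienophile; maleic anhydride would give the all-cis endo adduct A2.
- The retron needs a dienophile with oxygen on C8 and the acrylate carbon on C7. The only alkene with that pattern is the enol-lactone tautomer of ring B, which is electron-rich, unstable toward its conjugated isomer and mismatched with an electron-rich diene.
- With an acceptor dienophile, C8 arrives as a carbon substituent. A2 would then need a carboxyl-to-oxygen degradation at C8 with retention and a one-carbon adjustment at C7.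
- A1 must also be geometrically pure, and an external chiral catalyst is needed because C4 is too remote to bias the diene face.
- The cycloaddition would close the ring but leave most of the functional problem, at the cost of many more steps.

**Alternative 2:** Cyclohexenone annulation. Cut C6–C7 (conjugate addition of an acyl-anion equivalent of 6 to a C8-oxygenated butenolide) and C5=C10 (intramolecular aldol condensation) to reach enone A3, then reduce C6 from the convex face and methylenate ring B.
- A3 has a C6 ketone, an acyloxy leaving group on C8 and C5=C10 in the same ring. E1cB loss of the carboxylate followed by tautomerisation would give phenol A4 irreversibly.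
- In the open 1,5-diketone precursor, O-8 is β to both carbonyls, and the condensation needs acid or base and heat, so this pathway is expected to compete.
- Late methylenation would need a strong base in the presence of two acetates.
- The chosen route creates C6 and C8 directly at the alcohol oxidation level and never has a carbonyl in ring A.

**Alternative 3:** Intramolecular Barbier allylation. Cut C6–C7 inside ring A: the bromomethyl butenolide A5, tethered to a (Z)-enal, would close ring A with zinc or CrCl2 and form C6, C7 and C11=C13 at once, with the cis ring fusion enforced by the tether.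
- A5 needs a geometrically pure tetrasubstituted (Z)-enal. Every stereodefined access goes through a cyclic template and costs six or more steps.
- In the butenolide, C8 is trans to the CH2–metal carbon. The closed chair then puts C8 and the aldehyde residue both equatorial and is expected to give the 6-epi alcohol A6, which would need inversion at a hindered allylic carbinol on the concave face.
- The chosen plan keeps the acrylate open-chain with Z-geometry, for which the same chair gives the required syn relationship, and moves ring closure to C5=C10.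

Key step: step 14

## Route

Step 1
Reactants: 1 (S)-citronellal [(3S)-3,7-dimethyloct-6-enal]
Product: 2 (6S)-8,8-dimethoxy-2,6-dimethyloct-2-ene
Conditions: HC(OMe)3, MeOH, PPTS (cat.), 0 °C to rt
Reagents that add atoms: trimethyl orthoformate COC(OC)OC
Why: Acid-catalysed acetalisation with the orthoformate as water scavenger; the weak acid avoids the carbonyl-ene cyclisation of citronellal, and the C4 stereocentre (bought) is not touched.

Step 2
Reactants: 2 (6S)-8,8-dimethoxy-2,6-dimethyloct-2-ene
Product: 4 (4S)-6,6-dimethoxy-4-methylhexan-1-ol, via dimethoxy aldehyde 3 (not isolated)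
Conditions: O3, CH2Cl2/MeOH 4:1, −78 °C; then NaBH4, −78 °C to rt
Reagents that add atoms: ozone [O-][O+]=O
Why: Ozonolysis of the only alkene with reductive work-up gives the C1 alcohol; the acetal is inert to ozone and borohydride.

Step 3
Reactants: 4 (4S)-6,6-dimethoxy-4-methylhexan-1-ol
Product: 5 (4S)-6,6-dimethoxy-4-methylhexyl acetate
Conditions: Ac2O, pyridine, DMAP (cat.), CH2Cl2, 0 °C to rt
Reagents that add atoms: acetic anhydride CC(=O)OC(C)=O
Why: DMAP-catalysed acetylation installs the C1 acetate of the target at the outset.

Step 4
Reactants: 5 (4S)-6,6-dimethoxy-4-methylhexyl acetate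
Product: 6 (4S)-4-methyl-6-oxohexyl acetate
Conditions: PPTS (cat.), acetone/H2O 9:1, 50 °C
Reagents that add atoms: water O
Why: Mild acetal hydrolysis frees the C6 aldehyde; the primary acetate survives weak aqueous acid and C4 is β to the carbonyl, so it cannot enolise away.

Step 5
Reactants: 6 (4S)-4-methyl-6-oxohexyl acetate
Product: 7 (4S)-5-formyl-4-methylhex-5-en-1-yl acetate
Conditions: 37% aq. CH2O, pyrrolidine (10 mol%), propionic acid (10 mol%), i-PrOH, 45 °C
Reagents that add atoms: formaldehyde C=O
Why: Organocatalytic α-methylenation of an aldehyde (enamine Mannich condensation, then β-elimination of the amine) puts the methylidene handle on C5; α-branched enals form iminium ions reluctantly, which protects C4 from γ-deprotonation.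

Step 6
Reactants: 8 2-methylpropene; 9 methyl glyoxylate
Product: 10 methyl (2R)-2-hydroxy-4-methylpent-4-enoate
Conditions: (R)-BINOL (10 mol%), TiCl2(O-i-Pr)2 (10 mol%), 4 Å MS, CH2Cl2, −30 °C
Reagents that add atoms: none
Why: Catalytic asymmetric glyoxylate-ene (carbonyl-ene) reaction forms C8–C9; C8 is set by the chiral tetravalent titanium–BINOL Lewis acid, the (R)-ligand being expected to give the (R)-alcohol through the six-membered ene transition state.

Step 7
Reactants: 10 methyl (2R)-2-hydroxy-4-methylpent-4-enoate
Product: 11 methyl (2R)-2-[(tert-butyldimethylsilyl)oxy]-4-methylpent-4-enoate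
Conditions: TBSCl, imidazole, DMF, rt
Reagents that add atoms: tert-butyldimethylsilyl chloride CC(C)(C)[Si](C)(C)Cl
Why: Standard silylation gives a non-chelating ether on O-8, which is needed for the facial control in step 11.

Step 8
Reactants: 11 methyl (2R)-2-[(tert-butyldimethylsilyl)oxy]-4-methylpent-4-enoate
Product: 12 (2R)-2-[(tert-butyldimethylsilyl)oxy]-4-methylpent-4-enal
Conditions: i-Bu2AlH (1.05 equiv), CH2Cl2, −78 °C; Rochelle salt work-up
Reagents that add atoms: none
Why: Partial reduction of an ester with one hydride equivalent at −78 °C; α-silyloxy esters are reliable substrates and the non-basic conditions keep C8 intact.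

Step 9
Reactants: 12 (2R)-2-[(tert-butyldimethylsilyl)oxy]-4-methylpent-4-enal; 13 methyl acrylate
Product: 14 methyl (4R)-4-[(tert-butyldimethylsilyl)oxy]-3-hydroxy-6-methyl-2-methylidenehept-6-enoate (mixture of C3 epimers)
Conditions: DABCO (1 equiv), methyl acrylate (3 equiv), MeOH, rt
Reagents that add atoms: none
Why: Morita–Baylis–Hillman reaction forms C7–C11; α-alkoxy aldehydes are activated acceptors, and the new carbinol centre is inconsequential because it becomes sp2 in step 10.

Step 10
Reactants: 14 methyl (4R)-4-[(tert-butyldimethylsilyl)oxy]-3-hydroxy-6-methyl-2-methylidenehept-6-enoate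
Product: 15 methyl (2Z,4R)-2-(bromomethyl)-4-[(tert-butyldimethylsilyl)oxy]-6-methylhepta-2,6-dienoate
Conditions: NBS, Me2S, CH2Cl2, 0 °C (reagent premixed), then 14, 0 °C to rt
Reagents that add atoms: N-bromosuccinimide O=C1CCC(=O)N1Br
Why: Corey–Kim-type activation of the allylic alcohol and SN2′ displacement by bromide; the trisubstituted enoate forms with C8 trans to the ester (Z), the usual and thermodynamically preferred geometry.

Step 11
Reactants: 7 (4S)-5-formyl-4-methylhex-5-en-1-yl acetate; 15 methyl (2Z,4R)-2-(bromomethyl)-4-[(tert-butyldimethylsilyl)oxy]-6-methylhepta-2,6-dienoate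
Product: 17 methyl (3S,4R)-3-[(1R,3S)-6-acetoxy-1-hydroxy-3-methyl-2-methylidenehexyl]-4-[(tert-butyldimethylsilyl)oxy]-6-methyl-2-methylidenehept-6-enoate, via allylzinc bromide 16 (not isolated)
Conditions: Zn dust (activated), THF/sat. aq. NH4Cl 1:1, 0 °C to rt
Reagents that add atoms: none
Why: Zinc-mediated Barbier 2-(alkoxycarbonyl)allylation: 16 adds through its γ-carbon C7 to the aldehyde and regenerates the acrylate C11=C13. The Zimmerman–Traxler chair from the Z-allyl unit (C8 axial, aldehyde residue equatorial) gives the syn C6/C7 pair. The C7 face is chosen by C8 through allylic 1,3-strain (H-8 eclipsing C7=C11, aldehyde anti to the C9 chain, silyloxy outside), so C6 and C7 are both relayed from C8 in one event.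

Step 12
Reactants: 17 methyl (3S,4R)-3-[(1R,3S)-6-acetoxy-1-hydroxy-3-methyl-2-methylidenehexyl]-4-[(tert-butyldimethylsilyl)oxy]-6-methyl-2-methylidenehept-6-enoate
Product: 18 methyl (3S,4R)-3-[(1R,3S)-1,6-diacetoxy-3-methyl-2-methylidenehexyl]-4-[(tert-butyldimethylsilyl)oxy]-6-methyl-2-methylidenehept-6-enoate
Conditions: Ac2O, pyridine, DMAP (cat.), CH2Cl2, 0 °C
Reagents that add atoms: acetic anhydride CC(=O)OC(C)=O
Why: DMAP-catalysed acetylation installs the C6 acetate of the target and blocks O-6, so that only O-8 can close ring B later.

Step 13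
Reactants: 18 methyl (3S,4R)-3-[(1R,3S)-1,6-diacetoxy-3-methyl-2-methylidenehexyl]-4-[(tert-butyldimethylsilyl)oxy]-6-methyl-2-methylidenehept-6-enoate
Product: 20 (4R,5R)-4-[(1R,3S)-1,6-diacetoxy-3-methyl-2-methylidenehexyl]-3-methylidene-5-(2-methylprop-2-en-1-yl)oxolan-2-one, via hydroxy ester 19 (not isolated)
Conditions: HF·pyridine, THF, 0 °C to rt; then CSA (cat.), CH2Cl2, rt
Reagents that add atoms: none
Why: Fluoride-mediated desilylation followed by acid-catalysed lactonisation of the γ-hydroxy ester (5-exo-trig acyl substitution) closes ring B on O-8 with retention at C8; acidic conditions keep both acetates and disfavour O-6 to O-8 acetyl migration relative to five-membered ring closure.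

Step 14
Reactants: 20 (4R,5R)-4-[(1R,3S)-1,6-diacetoxy-3-methyl-2-methylidenehexyl]-3-methylidene-5-(2-methylprop-2-en-1-yl)oxolan-2-one
Product: 21 1,6-O,O-diacetylbritannilactone [(3aR,4R,7aR)-5-[(2S)-5-acetoxypentan-2-yl]-6-methyl-3-methylidene-2-oxo-2,3,3a,4,7,7a-hexahydro-1-benzofuran-4-yl acetate]
Conditions: RuCl2(=CH-C6H4-2-O-i-Pr)[1,3-bis(2-methylphenyl)imidazolidin-2-ylidene] (second-generation Hoveyda–Grubbs-type catalyst, 10 mol% in two portions), 1,4-benzoquinone (20 mol%), toluene (2 mM), 80 °C, argon sparge
Reagents that add atoms: none
Why: Mechanism: olefin metathesis by the Chauvin cycle; the ruthenium alkylidene first exchanges with the less hindered 2-methylallyl alkene to give a Ru=C10 alkylidene, which adds across the C5 methylidene to a ruthenacyclobutane whose cycloreversion forms C5=C10 and releases ethene. The closest known reaction type is ring-closing metathesis to tetrasubstituted cyclohexenes with ruthenium catalysts carrying the small N,N′-di-o-tolyl carbene. The ring closed is the six-membered carbocycle (ring A), by ring-closing metathesis joining its two alkene carbons; the new alkene is endocyclic and its geometry is fixed by the ring. No stereocentre is formed or touched: C4, C6, C7 and C8 are carried from 20. The first selectivity needed is chemoselectivity against the C11=C13 acrylate, and it is secured by geometry: closure of C13 onto the 2-methylallyl group would need a bridgehead alkene in a 2-oxabicyclo[2.2.1] skeleton and closure onto C5 would need a cyclobutene. The second is ring closure over dimerisation, secured by the cis-β,γ-disubstituted lactone, which holds the two alkenes on one face, and by high dilution. The third is the absence of olefin migration, for which benzoquinone scavenges ruthenium hydrides. The step will be slow because C5 lies between two tertiary carbons, hence the small carbene ligand, 80 °C and removal of ethene.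

## Compound list

1 | (S)-citronellal [(3S)-3,7-dimethyloct-6-enal] | C[C@@H](CCC=C(C)C)CC=O | starting material
2 | (6S)-8,8-dimethoxy-2,6-dimethyloct-2-ene | COC(OC)C[C@@H](C)CCC=C(C)C | intermediate
3 | (4S)-6,6-dimethoxy-4-methylhexanal | COC(OC)C[C@@H](C)CCC=O | intermediate
4 | (4S)-6,6-dimethoxy-4-methylhexan-1-ol | COC(OC)C[C@@H](C)CCCO | intermediate
5 | (4S)-6,6-dimethoxy-4-methylhexyl acetate | COC(OC)C[C@@H](C)CCCOC(C)=O | intermediate
6 | (4S)-4-methyl-6-oxohexyl acetate | O=CC[C@@H](C)CCCOC(C)=O | intermediate
7 | (4S)-5-formyl-4-methylhex-5-en-1-yl acetate | C=C(C=O)[C@@H](C)CCCOC(C)=O | intermediate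
8 | 2-methylpropene | CC(C)=C | starting material
9 | methyl glyoxylate | COC(=O)C=O | starting material
10 | methyl (2R)-2-hydroxy-4-methylpent-4-enoate | COC(=O)[C@H](O)CC(C)=C | intermediate
11 | methyl (2R)-2-[(tert-butyldimethylsilyl)oxy]-4-methylpent-4-enoate | COC(=O)[C@H](O[Si](C)(C)C(C)(C)C)CC(C)=C | intermediate
12 | (2R)-2-[(tert-butyldimethylsilyl)oxy]-4-methylpent-4-enal | O=C[C@H](O[Si](C)(C)C(C)(C)C)CC(C)=C | intermediate
13 | methyl acrylate | C=CC(=O)OC | starting material
14 | methyl (4R)-4-[(tert-butyldimethylsilyl)oxy]-3-hydroxy-6-methyl-2-methylidenehept-6-enoate (C3 epimers) | COC(=O)C(=C)C(O)[C@H](O[Si](C)(C)C(C)(C)C)CC(C)=C | intermediate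
15 | methyl (2Z,4R)-2-(bromomethyl)-4-[(tert-butyldimethylsilyl)oxy]-6-methylhepta-2,6-dienoate | COC(=O)/C(CBr)=C/[C@H](O[Si](C)(C)C(C)(C)C)CC(C)=C | intermediate
16 | bromo{(2Z,4R)-4-[(tert-butyldimethylsilyl)oxy]-2-(methoxycarbonyl)-6-methylhepta-2,6-dien-1-yl}zinc | COC(=O)/C(C[Zn]Br)=C/[C@H](O[Si](C)(C)C(C)(C)C)CC(C)=C | intermediate
17 | methyl (3S,4R)-3-[(1R,3S)-6-acetoxy-1-hydroxy-3-methyl-2-methylidenehexyl]-4-[(tert-butyldimethylsilyl)oxy]-6-methyl-2-methylidenehept-6-enoate | COC(=O)C(=C)[C@H]([C@H](O[Si](C)(C)C(C)(C)C)CC(C)=C)[C@@H](O)C(=C)[C@@H](C)CCCOC(C)=O | intermediate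
18 | methyl (3S,4R)-3-[(1R,3S)-1,6-diacetoxy-3-methyl-2-methylidenehexyl]-4-[(tert-butyldimethylsilyl)oxy]-6-methyl-2-methylidenehept-6-enoate | COC(=O)C(=C)[C@H]([C@H](O[Si](C)(C)C(C)(C)C)CC(C)=C)[C@@H](OC(C)=O)C(=C)[C@@H](C)CCCOC(C)=O | intermediate
19 | methyl (3R,4R)-3-[(1R,3S)-1,6-diacetoxy-3-methyl-2-methylidenehexyl]-4-hydroxy-6-methyl-2-methylidenehept-6-enoate | COC(=O)C(=C)[C@H]([C@H](O)CC(C)=C)[C@@H](OC(C)=O)C(=C)[C@@H](C)CCCOC(C)=O | intermediate
20 | (4R,5R)-4-[(1R,3S)-1,6-diacetoxy-3-methyl-2-methylidenehexyl]-3-methylidene-5-(2-methylprop-2-en-1-yl)oxolan-2-one | C=C1C(=O)O[C@H](CC(C)=C)[C@@H]1[C@@H](OC(C)=O)C(=C)[C@@H](C)CCCOC(C)=O | intermediate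
21 | 1,6-O,O-diacetylbritannilactone [(3aR,4R,7aR)-5-[(2S)-5-acetoxypentan-2-yl]-6-methyl-3-methylidene-2-oxo-2,3,3a,4,7,7a-hexahydro-1-benzofuran-4-yl acetate] | C=C1C(=O)O[C@@H]2CC(C)=C([C@@H](C)CCCOC(C)=O)[C@H](OC(C)=O)[C@H]12 | target

## Step count and least certain steps

Total step count: 14. Longest linear sequence: 9 steps (steps 1–5 and 11–14 from 1; equally steps 6–10 and 11–14 from 8 and 9).

**Step 14 (key step).** The most likely failure is that the Ru=C10 alkylidene does not engage the C5 methylidene, which sits between two tertiary carbons (C4 and C6). Catalyst decomposition, hydride-induced alkene migration (C11=C13 into ring B, or the 2-methylallyl group to its internal isomer) and dimerisation at the 2-methylallyl terminus would then outrun ring closure.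

Fallback (relay ring-closing metathesis; sets out from 6, returns at 21):
- 6 would be condensed with 2-(allyloxy)acetaldehyde (amine-catalysed cross-aldol condensation) to the relay enal (4S)-5-formyl-4-methyl-7-(prop-2-en-1-yloxy)hept-5-en-1-yl acetate F1.
- Zinc-mediated coupling of F1 with 15, as in step 11, would give methyl (3S,4R)-3-{(1R,3S)-6-acetoxy-1-hydroxy-3-methyl-2-[2-(prop-2-en-1-yloxy)ethylidene]hexyl}-4-[(tert-butyldimethylsilyl)oxy]-6-methyl-2-methylidenehept-6-enoate F2.
- Acetylation would give the corresponding 1,6-diacetate F3.
- HF·pyridine and then acid would give (4R,5R)-4-{(1R,3S)-1,6-diacetoxy-3-methyl-2-[2-(prop-2-en-1-yloxy)ethylidene]hexyl}-3-methylidene-5-(2-methylprop-2-en-1-yl)oxolan-2-one F4.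
- In F4 the catalyst loads on the unhindered terminal allyl ether alkene, expels 2,5-dihydrofuran and is thereby delivered as a carbene to C5. This carbene closes onto the 2-methylallyl alkene and gives 21 with loss of ethene.

**Step 11.** The most likely failure is poor π-facial selectivity at C7 of 16. Addition anti to the silyloxy group instead of anti to the C9 chain would give the 7,8-anti series, which closes to a trans-lactone; the two allylic 1,3-strain models (alkyl anti versus alkoxy anti) point in opposite directions, so this is a real uncertainty. Some erosion of the syn C6/C7 preference is also possible if the allylzinc loses its geometry.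

Fallback (catalyst-controlled allylboration; sets out from 15, returns at 17): 15 would be converted by palladium-catalysed borylation with B2pin2 into methyl (2E,4R)-4-[(tert-butyldimethylsilyl)oxy]-6-methyl-2-[(4,4,5,5-tetramethyl-1,3,2-dioxaborolan-2-yl)methyl]hepta-2,6-dienoate F5. F5 would be added to 7 under chiral BINOL-derived phosphoric acid catalysis. The closed chair of allylboration keeps the syn C6/C7 relationship, while the catalyst rather than C8 selects the aldehyde face and, through the chair, the C7 face.

**Step 9.** The most likely failure is a slow amine-catalysed addition to the α-branched aldehyde, during which 12 can epimerise at C8 through its enol or suffer silyl migration. This would lower the enantiomeric purity from which the whole triad is relayed.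

Fallback (preformed vinylmetal; sets out from 12, returns at 14): hydroalumination of methyl propiolate with i-Bu2AlH and N-methylmorpholine N-oxide gives methyl 2-(diisobutylalumanyl)prop-2-enoate F7. F7 adds to 12 at 0 °C under non-basic conditions and gives 14 after aqueous work-up.

**Step 10.** The most likely failure is electrophilic bromination of the electron-rich 2-methylallyl alkene by the bromosulfonium reagent, or SN2 instead of SN2′ substitution, which would give the secondary bromide and loss of alkene geometry.

Fallback (π-allylpalladium umpolung; sets out from 14, returns at 17): 14 would be acetylated to methyl (4R)-3-acetoxy-4-[(tert-butyldimethylsilyl)oxy]-6-methyl-2-methylidenehept-6-enoate F6. F6 would be coupled directly with 7 using Pd(PPh3)4 (zerovalent palladium) and InI (monovalent indium) in THF/H2O. This turns the allylic acetate in situ into the same γ-substituted 2-(methoxycarbonyl)allyl nucleophile, so 15 and 16 are bypassed.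

## Further compounds

F1 | step 14 | (4S)-5-formyl-4-methyl-7-(prop-2-en-1-yloxy)hept-5-en-1-yl acetate (E/Z mixture) | O=CC(=CCOCC=C)[C@@H](C)CCCOC(C)=O
F2 | step 14 | methyl (3S,4R)-3-{(1R,3S)-6-acetoxy-1-hydroxy-3-methyl-2-[2-(prop-2-en-1-yloxy)ethylidene]hexyl}-4-[(tert-butyldimethylsilyl)oxy]-6-methyl-2-methylidenehept-6-enoate | COC(=O)C(=C)[C@H]([C@H](O[Si](C)(C)C(C)(C)C)CC(C)=C)[C@@H](O)C(=CCOCC=C)[C@@H](C)CCCOC(C)=O
F3 | step 14 | methyl (3S,4R)-3-{(1R,3S)-1,6-diacetoxy-3-methyl-2-[2-(prop-2-en-1-yloxy)ethylidene]hexyl}-4-[(tert-butyldimethylsilyl)oxy]-6-methyl-2-methylidenehept-6-enoate | COC(=O)C(=C)[C@H]([C@H](O[Si](C)(C)C(C)(C)C)CC(C)=C)[C@@H](OC(C)=O)C(=CCOCC=C)[C@@H](C)CCCOC(C)=O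
F4 | step 14 | (4R,5R)-4-{(1R,3S)-1,6-diacetoxy-3-methyl-2-[2-(prop-2-en-1-yloxy)ethylidene]hexyl}-3-methylidene-5-(2-methylprop-2-en-1-yl)oxolan-2-one | C=C1C(=O)O[C@H](CC(C)=C)[C@@H]1[C@@H](OC(C)=O)C(=CCOCC=C)[C@@H](C)CCCOC(C)=O
F5 | step 11 | methyl (2E,4R)-4-[(tert-butyldimethylsilyl)oxy]-6-methyl-2-[(4,4,5,5-tetramethyl-1,3,2-dioxaborolan-2-yl)methyl]hepta-2,6-dienoate | COC(=O)/C(CB1OC(C)(C)C(C)(C)O1)=C/[C@H](O[Si](C)(C)C(C)(C)C)CC(C)=C
F6 | step 10 | methyl (4R)-3-acetoxy-4-[(tert-butyldimethylsilyl)oxy]-6-methyl-2-methylidenehept-6-enoate (C3 epimers) | COC(=O)C(=C)C(OC(C)=O)[C@H](O[Si](C)(C)C(C)(C)C)CC(C)=C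
F7 | step 9 | methyl 2-(diisobutylalumanyl)prop-2-enoate | COC(=O)C(=C)[Al](CC(C)C)CC(C)C
A1 | alternative 1 | (1E)-2-[(2S)-5-acetoxypentan-2-yl]-3-methylbuta-1,3-dien-1-yl acetate | CC(=O)O/C=C(/C(C)=C)[C@@H](C)CCCOC(C)=O
A2 | alternative 1 | (3aR,4R,7aR)-5-[(2S)-5-acetoxypentan-2-yl]-6-methyl-1,3-dioxo-1,3,3a,4,7,7a-hexahydro-2-benzofuran-4-yl acetate | O=C1OC(=O)[C@@H]2CC(C)=C([C@@H](C)CCCOC(C)=O)[C@H](OC(C)=O)[C@H]12
A3 | alternative 2 | (4S)-4-[(3aR,7aR)-6-methyl-2,4-dioxo-2,3,3a,4,7,7a-hexahydro-1-benzofuran-5-yl]pentyl acetate | C1C(=O)O[C@@H]2CC(C)=C([C@@H](C)CCCOC(C)=O)C(=O)[C@H]12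
A4 | alternative 2 | {3-[(2S)-5-acetoxypentan-2-yl]-2-hydroxy-4-methylphenyl}acetic acid | OC(=O)Cc1ccc(C)c([C@@H](C)CCCOC(C)=O)c1O
A5 | alternative 3 | (4S,5Z)-7-[(2R)-4-(bromomethyl)-5-oxo-2,5-dihydrofuran-2-yl]-5-formyl-4,6-dimethylhept-5-en-1-yl acetate | O=C/C(=C(C)\C[C@H]1OC(=O)C(CBr)=C1)[C@@H](C)CCCOC(C)=O
A6 | alternative 3 | 6-epi-1-O-acetylbritannilactone [(4S)-4-[(3aS,4S,7aR)-4-hydroxy-6-methyl-3-methylidene-2-oxo-2,3,3a,4,7,7a-hexahydro-1-benzofuran-5-yl]pentyl acetate] | C=C1C(=O)O[C@@H]2CC(C)=C([C@@H](C)CCCOC(C)=O)[C@@H](O)[C@H]12
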